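(Readings and results are simulated with constants of no real substance; noise was put on by code.)

The closed, stirred vessel was to take 1.0 M of substrate, after two runs at higher charges.

| flask | substrate | remark | time |
|---|---|---|---|
| winter | 1.4 M | run made earlier |  |
| autumn | 2.2 M | run made earlier |  |
| flask | 1.0 M |  | 10 h |

| run | time / h | side product A / % | target / % |
|---|---|---|---|
| winter | 0.833 | 0.9 | 9.2 |
| winter | 1.50 | 2.6 | 16.5 |
| winter | 2.50 | 6.2 | 21.5 |
| winter | 3.00 | 8.3 | 21.7 |
| winter | 4.00 | 10.7 | 17.9 |
| winter | 5.00 | 13.8 | 15.6 |
| winter | 6.00 | 17.7 | 13.0 |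
| autumn | 0.333 | 0 | 2.2 |
| autumn | 1.00 | 1.7 | 11.3 |
| autumn | 1.50 | 3.1 | 16.5 |
| autumn | 2.50 | 6.6 | 20.5 |
| autumn | 4.00 | 11.3 | 19.8 |
| autumn | 5.00 | 15.0 | 15.9 |
| autumn | 6.00 | 17.3 | 12.0 |

(readings scatter by 0.5 percentage points)

- ratio of side product A to target at 15 min
- ratio of side product A to target at 10 h
- which of side product A and target there is more of at 10 h



The autumn run carried 1.57 times the winter charge, yet at 6.00 h its target differed from winter's by 1 percentage point and its side product A by 0.4 points, with a reading scatter of 0.5 points. So I read both runs as first-order, with percentages following time and not charge, and I treated them as one curve for the new flask.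

The fading rate k of target is its fractional loss per hour late in the run, pooled over both runs from 4.00 h to 6.00 h:

k = 0.205 h⁻¹

target at 10 h = 12.5 % × exp(−k × 4.00 h) = 5.50 %

At 6.00 h, side product A plus target averaged 30.0 %. I assumed that sum held and put the first answer back in:

side product A at 10 h = 24.5 %, ratio = 4.46

For 15 min in the new flask I carried over the ratio of the earliest winter pair, at 0.833 h, which was 0.0978; this is a rough reading, with side product A at 0.9 % against a scatter of 0.5 points.

The forecast gave 0.02 at 15 min and 4.2 at 10 h, below both my figures, with side product A ahead: “This assumes the plateau holds and A is stable.”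

The flask gave 0.0904 at 15 min and 4.99 at 10 h, with 24.9 % of side product A against 5.00 % of target.

    substrate ⇌ dormant form (K = 0.610, k = 0.210 h⁻¹)
    intermediate B → side product B (k = 0.140 h⁻¹)
    target → over-reaction product (k = 0.390 h⁻¹)
    substrate ⇌ intermediate B (K = 1.60, k = 0.560 h⁻¹)
    intermediate A → side product A (k = 0.200 h⁻¹)
    substrate → intermediate A (k = 0.220 h⁻¹)
    intermediate B → target (k = 1.00 h⁻¹)

Applied to the flask's 15.9 % of target at 5.00 h, k gives 5.69 % at 10 h, against the 5.00 % that stood there. In the flask intermediate A, which turns into side product A, was made 3.75 times as fast as it was used up at 0.966 h, each step taken net, and that quotient had become 0.252 at 10.0 h. With 2.5 M of substrate, k holds no charge term, so it gives 5.50 % of target and a ratio of 4.46 again. The computed result for that flask was 5.00 % of target and a ratio of 4.99.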